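1. Start from the leftover. In the eta run at 20.0 min, target and side product hold 46.0% of the starting material charged, so 54.0% appears in no reading. In the epsilon run at 20.0 min they hold 55.0%.

| setting | eta | epsilon | flask |
|---|---|---|---|
| starting material | 0.12 M | 0.19 M | 0.25 M |
| partner | 1.2 equiv | 1.2 equiv | 1.20 equiv |
| protic impurity | 0.25 M | 0.25 M | 0.250 M |
| capture agent | 0.025 M | 0.025 M | 0.0250 M |
| remark | run made earlier | run made earlier |  |
| time |  |  | 30 min |

- eta (time / min: target / %, side product / %): 1.33: 16, 2; 2.50: 26, 4; 4.00: 34, 4; 6.00: 39, 1; 10.0: 39, 2; 20.0: 44, 2
- epsilon (time / min: target / %, side product / %): 1.33: 19, 3; 4.00: 45, 3; 6.00: 52, 7; 10.0: 54, 6; 15.0: 52, 5; 20.0: 51, 4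

(scatter of a reading: 2 percentage points)

1. at 30 min, what has stopped the reaction, if anything has (all of the starting material has reacted / it is still moving / the partner has run out first / forward and back rates have come level)
2. target at 30 min, in percent of the starting material charged
3. side product at 30 min, in percent of the starting material charged

- the reaction counts as stopped when no species that holds the starting material changes by six tenths of a point or more over the second half of the time

2. Read the leftover as a competition: suppose partner and protic impurity both take starting material. Set the zero of the scale at an even split for equal concentrations, a factor of 1.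

3. Divide the odds, held over leftover, by charged c(partner)/c(protic impurity). The eta readings give 1.48, the epsilon readings 1.34. Their mean, 1.41, is the split factor, a selectivity factor, and it lies above the even split.

4. Apply it to this flask. The ratio is 1.20, so the odds are 1.69. Expect 62.8% held as target plus side product.

5. Expect this flask to have stopped by 30 min, with the starting material reacted away. Epsilon target reads 54% at 10.0 min and 51% at 20.0 min, flat within the scatter. Add no protic impurity: in this reckoning the odds fall as c(protic impurity) rises.

6. The forecast says forward and back rates have come level, target 56% (51% to 62%), side product 5.5% (2.5% to 9%). Its ground is a reversible step from starting material and partner to target, for which “relaxation takes a few minutes, which matches the runs”. Its two yields add to 61.5%, a little below my held share.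

7. The flask gives: all of the starting material has reacted, target 56.0%, side product 5.69%. Starting material stands at 0% at 30.0 min, so the yields agree with the forecast and the stop does not. The split factor reckoned 62.8% held; the flask holds 61.7%.

    starting material + partner → intermediate A (k = 0.118 L mol⁻¹ s⁻¹)
    intermediate A → target (k = 0.00878 s⁻¹)
    partner + intermediate A → side product (k = 0.00685 L mol⁻¹ s⁻¹)
    partner + intermediate A ⇌ intermediate B (K = 1.70 L mol⁻¹, k = 0.408 L mol⁻¹ s⁻¹)
    starting material + protic impurity → quenched substrate (k = 0.0523 L mol⁻¹ s⁻¹)
    capture agent + intermediate A → trapped intermediate (k = 0.0472 L mol⁻¹ s⁻¹)

8. Take the neighbour flask with 0.62 M protic impurity. The ratio is 0.484, the odds 0.682, so expect 40.5% held. It gives target 38.3% and side product 5.12%, together 43.4%.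

The data come from a simulation from invented constants, noise included.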